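## The problem

Gnetumontanin B is built from two 2,3-diaryl-2,3-dihydrobenzofurans joined head to tail. The outer ring system (O1, C2, C3, C3a–C7a) carries a hydroxyl at C4 and the (E)-4-hydroxystyryl group at C6, and its C2 is bonded directly to C7' of the inner ring system (O1', C2', C3', C3a'–C7a'). The inner system has a hydroxyl at C4' and a 2,4-dihydroxyphenyl group at C2'; C3 and C3' each carry a 3,5-dihydroxyphenyl group.

There are four stereocentres, (2S,3S,2'S,3'S), arranged as two trans pairs. Inside a pair one centre can steer the other: C2' is benzylic to a 2,4-dioxygenated ring, and C2 is benzylic to ring A' itself (O1' ortho and O4' para to C7'). Either C–O bond can therefore ionise reversibly and settle in the trans arrangement. The two pairs are separated by the C2–C7' biaryl-type link and cannot be trusted to control each other, so C3 and C3' each need reagent control.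

The sensitive features are nine phenols, an electron-rich stilbene (no hydrogenation, no strong protic acid) and the two easily ionised benzylic ether bonds. Ring A' has oxygen on both carbons flanking C3a' (C4' and C7a'), so an inner ring opened after O4' is free could reclose through the wrong oxygen.

The structural feature that opens the plan is the same in both five-membered rings. C3' (and C3) carries two aryl groups and no heteroatom, which is the substitution of a diaryl carbene. Its neighbour C2' (and C2) is a benzylic CH on the ring oxygen, which is the α-carbon of an aryl benzyl ether sitting 1,5 to that carbene.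

## Retrosynthesis

**Target 26 from 25 and 24.** The last operations are cleavage of nine O–CH3 bonds (25 to 26) and, before that, inversion of C2 in the cis-fused outer ring (24 to 25). Methyl ethers are chosen for all nine oxygens because they survive aryllithiums, hydrazine, MnO2 and carbenes. The two oxygens ortho to the future carbene carbons (O4, O4') must carry a group with no activated α-C–H, which excludes benzyl, allyl and methoxymethyl there. The price is a Lewis-acid deprotection at the end, which is treated as a risk below.

**Outer ring: 24 from hydrazone 22 (via diazo compound 23), and 22 from ketone 21.** The C2–C3 bond is cut. The neighbouring cut, C2–O1, would need an acyclic, stereodefined 1,2,2-triarylethanol. The C2–C3 cut needs only a diaryl ketone and an ether CH2, and it reuses the reaction of the key step, so one method validated once serves both rings. The forward reaction must set C3 under catalyst control on a substrate that already holds C2' and C3'.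

**Ether bond: 21 from alcohol 14 and phenol 20.** Cutting O1–CH2 divides the molecule into two halves of similar size. The forward step is a Mitsunobu etherification of an acidic ortho-acyl phenol with a primary benzylic alcohol.

**Stilbene half: 20 from 19, 19 from bromide 17 and Weinreb amide 2 (via aryllithium 18), 17 from aldehyde 15 and phosphonate 16.** The aryl–carbonyl bond is cut at the carbon between the two methoxy groups, and the alkene is cut by a Horner–Wadsworth–Emmons disconnection. Friedel–Crafts acylation of a 3,5-dimethoxystilbene would attack the wrong ring position. The bromine in 15 fixes the position and allows halogen–lithium exchange at −78 °C, where the stilbene is not attacked. Chelation-controlled removal of one ortho methyl then frees the phenol.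

**Inner half: 14 from aldehyde 13, 13 from cis acetal 12.** A C–H bond is cut (aldehyde reduction), then C2' is epimerised and the dioxolane hydrolysed in one acid treatment. The acetal is needed only to keep the formyl carbon silent towards hydrazine.

**Key disconnection: 12 from hydrazone 10 (via diaryldiazomethane 11).** The C2'–C3' bond is cut, which opens the five-membered ring and removes both stereocentres. The precursor is an achiral benzophenone hydrazone carrying a 2,4-dimethoxybenzyl ether. The forward reaction must choose the benzylic O–CH2 hydrogen over the C4' methoxy hydrogens and fix C3' through the catalyst. The kinetic cis relationship at C2' is corrected in step 8.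

**Precursor assembly: 10 from ketone 9, 9 from phenol 7 and alcohol 8, 7 from 6, 6 from 5, 5 from 4, 4 from 1 and 2 (via 3).** Ring A' is bought as 1,3-dimethoxybenzene. Lithiation between the methoxy groups and acylation with 2 give the symmetrical ketone 4. Its two ortho oxygens are then told apart by BCl3 (one methyl removed through the carbonyl chelate). The freed phenol directs formylation to its only open ortho position, which becomes C7'. Each step removes one element of complexity, and no regiochemical choice is left to chance.

## Roads not taken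

**Alternative 1:** Ring A' would be built rather than bought. Photochemical Wolff rearrangement of the unsaturated diazo ketone A1 gives a vinylketene that combines with the siloxyalkyne A2 (cycloaddition, cyclobutenone opening, six-electron closure) to give the phenol A3.
- Merits: the three oxygen and carbon substituents around ring A' come out differentiated without any selective demethylation or formylation. O4' arrives as a silyl ether that fluoride can remove. In that respect this road is better than the chosen plan, whose O4' methyl ether must be cleaved by a Lewis acid next to an ionisable C2'.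
- Weak points: the annulation creates no stereocentre. C2' and C3' must already be present in A2 as an acyclic pair, with C3' both benzylic and propargylic and therefore prone to prototropic loss of configuration. An enantioselective synthesis of A2 is a separate, unsolved problem. An aromatic ring that can be purchased is made in several steps.
- Comparison: the chosen plan sets against this a commercial arene, three short steps (2–4) for differentiation, and a catalytic ring closure that forms the C–C bond and the stereocentres together.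

**Alternative 2:** The outer C2–C7' and C3–C3a bonds would be made in one three-component step. The aryllithium from the inner bromide A4 adds to the styrenyl boronate A5, and a Pd(OAc)2/MandyPhos catalyst couples the boronate complex with the aryl triflate A6. The aryl group migrates from boron to carbon to give A7, whose C–B bond is later oxidised and closed to the ring.
- Merits: it is the most convergent of all the plans for the second half. Both outer stereocentres are set under ligand control in a single step. It avoids a second hindered hydrazone and a carbene in the presence of the stilbene. If it worked, it would be shorter than steps 13–16 here.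
- Weak points: A4 must first be made as a single enantiomer, so the inner ring problem that the chosen key step solves remains. The coupling would have to accept three departures from its usual substrates at once: a β-aryl alkenyl boronate, an ortho-substituted migrating aryl group, and a di-ortho-substituted aryl triflate. One of two equivalent protected oxygens must afterwards be freed and closed onto C2.
- Comparison: the chosen plan is less convergent but leans on one reaction type used twice on its established substrate class.

**Alternative 3:** The outer benzene ring would be formed by an intramolecular inverse-demand Diels–Alder reaction of the pyridazine A8 with its tethered alkynyl boronate. Loss of the two ring nitrogens gives A9 with the dihydrofuran ring fused in the same step.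
- Merits: regiochemistry is fixed by the tether. No metal is involved. The boron at C4 becomes the C4 hydroxyl by mild oxidation, so one fewer methyl ether has to be cleaved at the end; here this road is better than the chosen plan.
- Weak points: C2 and C3 must again be installed beforehand in an acyclic ether whose C3 is benzylic and propargylic. Pyridazines are reluctant dienes, and the temperatures needed threaten the ionisable C2–O bond (C2 is benzylic to a 2,4-dioxygenated ring), the C3 centre and the alkynyl boronate. The substituted pyridazine adds its own synthesis.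
- Comparison: the chosen plan closes the same ring at or below room temperature and creates the stereocentres in the ring-forming step.

Key step: step 7

Assumption 1: N,3,5-trimethoxy-N-methylbenzamide (2) is taken as a purchasable Weinreb amide; if it has to be made, 3,5-dimethoxybenzoyl chloride and N,O-dimethylhydroxylamine hydrochloride give it in one step.

Assumption 2: One enantiomer of Rh2(PTAD)4 (PTAD = (1-adamantyl)(N-phthalimido)acetate) is assumed to deliver the S configuration at the carbene-derived carbon in steps 7 and 15; its hand is not assigned in advance.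

## Steps

Step 1
Reactants: 1 1,3-dimethoxybenzene; 2 N,3,5-trimethoxy-N-methylbenzamide
Product: 4 (2,6-dimethoxyphenyl)(3,5-dimethoxyphenyl)methanone, via 2,6-dimethoxyphenyllithium 3 (not isolated)
Conditions: n-BuLi, THF, 0 °C → rt; then 2, −78 → 0 °C; H2O
Reagents that add atoms: none
Why: Directed ortho-metalation takes place between the two methoxy groups; Weinreb ketone synthesis then stops at the ketone because the chelated tetrahedral adduct persists until work-up.

Step 2
Reactants: 4 (2,6-dimethoxyphenyl)(3,5-dimethoxyphenyl)methanone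
Product: 5 (3,5-dimethoxyphenyl)(2-hydroxy-6-methoxyphenyl)methanone
Conditions: BCl3 (1.2 equiv), CH2Cl2, −78 → 0 °C; H2O
Reagents that add atoms: none
Why: Chelation-controlled ether cleavage: boron bridges the carbonyl oxygen and one ortho methoxy group, chloride removes that methyl only, and the resulting boron chelate protects the second ortho ether; the meta ethers are not touched.

Step 3
Reactants: 5 (3,5-dimethoxyphenyl)(2-hydroxy-6-methoxyphenyl)methanone
Product: 6 3-(3,5-dimethoxybenzoyl)-2-hydroxy-4-methoxybenzaldehyde
Conditions: MgCl2, Et3N, (CH2O)n, MeCN, reflux; then 1 M HCl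
Reagents that add atoms: paraformaldehyde (as formaldehyde), C=O
Why: Magnesium-mediated ortho-formylation (Casnati–Skattebøl): the magnesium phenoxide delivers formaldehyde to the only free ortho position, which is also para to the methoxy group, and a second formaldehyde oxidises the hydroxymethyl stage by hydride transfer.

Step 4
Reactants: 6 3-(3,5-dimethoxybenzoyl)-2-hydroxy-4-methoxybenzaldehyde
Product: 7 (3,5-dimethoxyphenyl)[3-(1,3-dioxolan-2-yl)-2-hydroxy-6-methoxyphenyl]methanone
Conditions: HOCH2CH2OH, p-TsOH·H2O (cat.), PhMe, reflux, Dean–Stark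
Reagents that add atoms: ethylene glycol, OCCO
Why: Acid-catalysed acetalisation of the aldehyde; the diaryl ketone, flanked by two ortho substituents and hydrogen-bonded to the phenol, should not ketalise.

Step 5
Reactants: 7 (3,5-dimethoxyphenyl)[3-(1,3-dioxolan-2-yl)-2-hydroxy-6-methoxyphenyl]methanone; 8 2,4-dimethoxybenzyl alcohol
Product: 9 {2-[(2,4-dimethoxyphenyl)methoxy]-3-(1,3-dioxolan-2-yl)-6-methoxyphenyl}(3,5-dimethoxyphenyl)methanone
Conditions: PPh3, DIAD, THF, 0 °C → rt
Reagents that add atoms: none
Why: Mitsunobu etherification of an acidic ortho-acyl phenol with a primary benzylic alcohol; it avoids the unstable 2,4-dimethoxybenzyl halides and keeps the acetal under neutral conditions.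

Step 6
Reactants: 9 {2-[(2,4-dimethoxyphenyl)methoxy]-3-(1,3-dioxolan-2-yl)-6-methoxyphenyl}(3,5-dimethoxyphenyl)methanone
Product: 10 hydrazone of 9, [(3,5-dimethoxyphenyl){2-[(2,4-dimethoxyphenyl)methoxy]-3-(1,3-dioxolan-2-yl)-6-methoxyphenyl}methylidene]hydrazine (E/Z mixture)
Conditions: N2H4·H2O (excess), n-BuOH, 110 °C, sealed tube, argon
Reagents that add atoms: hydrazine hydrate (as hydrazine), NN
Why: Hydrazone condensation, as in the first stage of a Wolff–Kishner reduction, driven by excess hydrazine and heat because the carbonyl is flanked by two ortho oxygens; acetal and benzyl ether are stable to the basic medium, and the C=N geometry is lost in the next step.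

Step 7
Reactants: 10 hydrazone of 9
Product: 12 (2R,3S)-2-(2,4-dimethoxyphenyl)-3-(3,5-dimethoxyphenyl)-7-(1,3-dioxolan-2-yl)-4-methoxy-2,3-dihydro-1-benzofuran (2,3-cis), via diaryldiazomethane 11 (not isolated)
Conditions: MnO2, CH2Cl2, 0 °C → rt; filtration; then slow addition to Rh2(PTAD)4 (1 mol %, antipode that leads to 12), CH2Cl2, 0 °C
Reagents that add atoms: none
Why: MnO2 dehydrogenates the hydrazone to the diaryldiazomethane 11, and the dirhodium carboxylate expels nitrogen to give a rhodium-bound diaryl carbene that has no acceptor group, is slow to dimerise and seeks the most hydridic C–H within reach. The closest known reaction type is the enantioselective intramolecular C–H insertion of donor/donor rhodium carbenes generated from 2-benzyloxybenzophenone hydrazones, which gives 2,3-diaryl-2,3-dihydrobenzofurans. The five-membered ring (O1', C2', C3', C3a', C7a') is closed through the C2'–C3' bond in a 1,5-insertion: hydride passes from the O–CH2 carbon to the carbene carbon across the array held by C3a', C7a' and O1', and the resulting oxocarbenium/benzyl-rhodium pair collapses at once. C3' is set by the catalyst, whose chiral carboxylate wall decides which carbene face receives the hydrogen. C2' follows from the geometry of that collapse, which should place the two aryl groups cis (2'R); this kinetic outcome is harmless because step 8 equilibrates C2', and any trans isomer formed directly converges there. The step needs chemoselectivity for the benzylic ether hydrogen over the C4' methoxy hydrogens, which are also 1,5 to the carbene; the benzylic hydrogen is activated by both the ether oxygen and the 2,4-dimethoxyphenyl ring, whereas a primary O–CH3 is a poor hydride donor. The acetal C–H at C7' sits meta to the carbene-bearing carbon and cannot reach it, and the methoxy groups of the 3,5-dimethoxyphenyl ring are likewise out of range. Slow addition of cold 11 to the catalyst keeps azine formation low.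

Step 8
Reactants: 12 (2R,3S)-cis acetal
Product: 13 (2S,3S)-2-(2,4-dimethoxyphenyl)-3-(3,5-dimethoxyphenyl)-4-methoxy-2,3-dihydro-1-benzofuran-7-carbaldehyde (2,3-trans)
Conditions: TFA, CH2Cl2/H2O, 0 °C → rt
Reagents that add atoms: water, O
Why: Acid-mediated epimerisation: reversible ionisation of C2'–O1' to the 2,4-dimethoxybenzyl cation and reclosure settles on the 2,3-trans ring while C3' is untouched, and the same acid hydrolyses the dioxolane. With O4' still methylated the ring can only reclose through O1'.

Step 9
Reactants: 13 (2S,3S)-trans aldehyde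
Product: 14 [(2S,3S)-2-(2,4-dimethoxyphenyl)-3-(3,5-dimethoxyphenyl)-4-methoxy-2,3-dihydro-1-benzofuran-7-yl]methanol
Conditions: NaBH4, MeOH/THF, 0 °C
Reagents that add atoms: none
Why: Borohydride reduction of an aryl aldehyde; no other group in 13 is reducible under these conditions.

Step 10
Reactants: 15 4-bromo-3,5-dimethoxybenzaldehyde; 16 diethyl (4-methoxybenzyl)phosphonate
Product: 17 2-bromo-1,3-dimethoxy-5-[(E)-2-(4-methoxyphenyl)ethenyl]benzene
Conditions: KOtBu, THF, 0 °C → rt
Reagents that add atoms: none
Why: Horner–Wadsworth–Emmons olefination of an aromatic aldehyde with a benzylic phosphonate, which should give the E-stilbene.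

Step 11
Reactants: 17 2-bromo-1,3-dimethoxy-5-[(E)-2-(4-methoxyphenyl)ethenyl]benzene; 2 N,3,5-trimethoxy-N-methylbenzamide
Product: 19 {2,6-dimethoxy-4-[(E)-2-(4-methoxyphenyl)ethenyl]phenyl}(3,5-dimethoxyphenyl)methanone, via aryllithium 18 (not isolated)
Conditions: n-BuLi, THF, −78 °C; then 2, −78 → 0 °C; H2O
Reagents that add atoms: none
Why: Bromine–lithium exchange at −78 °C is far faster than addition of butyllithium to the stilbene and fixes the acylation site between the two methoxy groups; Weinreb ketone synthesis follows as in step 1.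

Step 12
Reactants: 19 {2,6-dimethoxy-4-[(E)-2-(4-methoxyphenyl)ethenyl]phenyl}(3,5-dimethoxyphenyl)methanone
Product: 20 (3,5-dimethoxyphenyl){2-hydroxy-6-methoxy-4-[(E)-2-(4-methoxyphenyl)ethenyl]phenyl}methanone
Conditions: BCl3 (1.2 equiv), CH2Cl2, −78 → 0 °C; H2O
Reagents that add atoms: none
Why: The same chelation-controlled mono-demethylation as in step 2; the two ortho ethers are equivalent, and the non-chelated ethers and the alkene are inert to BCl3 at this temperature.

Step 13
Reactants: 14 [(2S,3S)-…-2,3-dihydro-1-benzofuran-7-yl]methanol; 20 (3,5-dimethoxyphenyl){2-hydroxy-6-methoxy-4-[(E)-2-(4-methoxyphenyl)ethenyl]phenyl}methanone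
Product: 21 (3,5-dimethoxyphenyl){2-{[(2S,3S)-2-(2,4-dimethoxyphenyl)-3-(3,5-dimethoxyphenyl)-4-methoxy-2,3-dihydro-1-benzofuran-7-yl]methoxy}-6-methoxy-4-[(E)-2-(4-methoxyphenyl)ethenyl]phenyl}methanone
Conditions: PPh3, DIAD, THF, 0 °C → rt
Reagents that add atoms: none
Why: Mitsunobu etherification; the primary benzylic alcohol is activated by its ortho and para oxygens and the ortho-acyl phenol is acidic enough, while the neutral conditions spare the acid-labile inner ring.

Step 14
Reactants: 21 aryl ether ketone
Product: 22 hydrazone of 21 (E/Z mixture)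
Conditions: N2H4·H2O (excess), n-BuOH, 110 °C, sealed tube, argon
Reagents that add atoms: hydrazine hydrate (as hydrazine), NN
Why: Hydrazone condensation as in step 6; oxygen is excluded so that no diimide forms to reduce the stilbene.

Step 15
Reactants: 22 hydrazone of 21
Product: 24 (2R,3S)-2-[(2S,3S)-2-(2,4-dimethoxyphenyl)-3-(3,5-dimethoxyphenyl)-4-methoxy-2,3-dihydro-1-benzofuran-7-yl]-3-(3,5-dimethoxyphenyl)-4-methoxy-6-[(E)-2-(4-methoxyphenyl)ethenyl]-2,3-dihydro-1-benzofuran (outer ring cis), via diaryldiazomethane 23 (not isolated)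
Conditions: MnO2, CH2Cl2, 0 °C → rt; filtration; then slow addition to Rh2(PTAD)4 (1–2 mol %, antipode that leads to 24), CH2Cl2, 0 °C
Reagents that add atoms: none
Why: The same donor/donor carbene 1,5-C–H insertion as in step 7; the ether CH2 is now attached to C7' of ring A' and is activated by O1, by O1' (ortho) and by the C4' methoxy group (para). The catalyst should set C3 as S, and any inner-ring material of the wrong handedness carried from step 7 ends up in a diastereomer that chromatography removes.

Step 16
Reactants: 24 outer-ring cis compound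
Product: 25 nona-O-methylgnetumontanin B, (2S,3S)-2-[(2S,3S)-2-(2,4-dimethoxyphenyl)-3-(3,5-dimethoxyphenyl)-4-methoxy-2,3-dihydro-1-benzofuran-7-yl]-3-(3,5-dimethoxyphenyl)-4-methoxy-6-[(E)-2-(4-methoxyphenyl)ethenyl]-2,3-dihydro-1-benzofuran
Conditions: TFA (about 5 vol %), CH2Cl2, 0 °C → rt
Reagents that add atoms: none
Why: Acid-mediated epimerisation at C2 by reversible C2–O1 ionisation, the cation being stabilised by O1' (ortho) and the C4' methoxy group (para) of ring A'; the inner ring is already trans and both O4 and O4' are methylated, so each ring can only reclose through its own ring oxygen. Dilute acid at 0 °C should not protonate the stilbene.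

Step 17
Reactants: 25 nona-O-methylgnetumontanin B
Product: 26 gnetumontanin B
Conditions: BBr3 (excess), CH2Cl2, −78 → 0 °C (25 added to the reagent); MeOH, then H2O
Reagents that add atoms: none
Why: Boron tribromide cleavage of aryl methyl ethers (bromide attack on the methyl group of each O–B adduct). Adding the substrate to excess reagent at −78 °C should tie up every methoxy group, including those on the rings that stabilise cations at C2' and C2, as electron-poor boron adducts before either benzylic C–O bond can ionise; the alkene is inert to the reagent.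

## Compound list

1 | 1,3-dimethoxybenzene | COc1cccc(OC)c1 | starting material
2 | N,3,5-trimethoxy-N-methylbenzamide | CON(C)C(=O)c1cc(OC)cc(OC)c1 | starting material
3 | 2,6-dimethoxyphenyllithium | [Li]c1c(OC)cccc1OC | intermediate (not isolated)
4 | (2,6-dimethoxyphenyl)(3,5-dimethoxyphenyl)methanone | COc1cccc(OC)c1C(=O)c1cc(OC)cc(OC)c1 | intermediate
5 | (3,5-dimethoxyphenyl)(2-hydroxy-6-methoxyphenyl)methanone | COc1cccc(O)c1C(=O)c1cc(OC)cc(OC)c1 | intermediate
6 | 3-(3,5-dimethoxybenzoyl)-2-hydroxy-4-methoxybenzaldehyde | COc1ccc(C=O)c(O)c1C(=O)c1cc(OC)cc(OC)c1 | intermediate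
7 | (3,5-dimethoxyphenyl)[3-(1,3-dioxolan-2-yl)-2-hydroxy-6-methoxyphenyl]methanone | COc1ccc(C2OCCO2)c(O)c1C(=O)c1cc(OC)cc(OC)c1 | intermediate
8 | 2,4-dimethoxybenzyl alcohol | COc1ccc(CO)c(OC)c1 | starting material
9 | {2-[(2,4-dimethoxyphenyl)methoxy]-3-(1,3-dioxolan-2-yl)-6-methoxyphenyl}(3,5-dimethoxyphenyl)methanone | COc1ccc(C2OCCO2)c(OCc2ccc(OC)cc2OC)c1C(=O)c1cc(OC)cc(OC)c1 | intermediate
10 | hydrazone of 9 (E/Z mixture) | COc1ccc(C2OCCO2)c(OCc2ccc(OC)cc2OC)c1C(=NN)c1cc(OC)cc(OC)c1 | intermediate
11 | 2-{3-[diazo(3,5-dimethoxyphenyl)methyl]-2-[(2,4-dimethoxyphenyl)methoxy]-4-methoxyphenyl}-1,3-dioxolane | COc1ccc(C2OCCO2)c(OCc2ccc(OC)cc2OC)c1C(=[N+]=[N-])c1cc(OC)cc(OC)c1 | intermediate (not isolated)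
12 | (2R,3S)-2-(2,4-dimethoxyphenyl)-3-(3,5-dimethoxyphenyl)-7-(1,3-dioxolan-2-yl)-4-methoxy-2,3-dihydro-1-benzofuran (cis) | O1CCOC1c1ccc(OC)c2c1O[C@@H](c1ccc(OC)cc1OC)[C@H]2c1cc(OC)cc(OC)c1 | intermediate
13 | (2S,3S)-2-(2,4-dimethoxyphenyl)-3-(3,5-dimethoxyphenyl)-4-methoxy-2,3-dihydro-1-benzofuran-7-carbaldehyde (trans) | O=Cc1ccc(OC)c2c1O[C@H](c1ccc(OC)cc1OC)[C@H]2c1cc(OC)cc(OC)c1 | intermediate
14 | [(2S,3S)-2-(2,4-dimethoxyphenyl)-3-(3,5-dimethoxyphenyl)-4-methoxy-2,3-dihydro-1-benzofuran-7-yl]methanol | OCc1ccc(OC)c2c1O[C@H](c1ccc(OC)cc1OC)[C@H]2c1cc(OC)cc(OC)c1 | intermediate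
15 | 4-bromo-3,5-dimethoxybenzaldehyde | COc1cc(C=O)cc(OC)c1Br | starting material
16 | diethyl (4-methoxybenzyl)phosphonate | CCOP(=O)(Cc1ccc(OC)cc1)OCC | starting material
17 | 2-bromo-1,3-dimethoxy-5-[(E)-2-(4-methoxyphenyl)ethenyl]benzene | COc1ccc(/C=C/c2cc(OC)c(Br)c(OC)c2)cc1 | intermediate
18 | {2,6-dimethoxy-4-[(E)-2-(4-methoxyphenyl)ethenyl]phenyl}lithium | COc1ccc(/C=C/c2cc(OC)c([Li])c(OC)c2)cc1 | intermediate (not isolated)
19 | {2,6-dimethoxy-4-[(E)-2-(4-methoxyphenyl)ethenyl]phenyl}(3,5-dimethoxyphenyl)methanone | COc1ccc(/C=C/c2cc(OC)c(C(=O)c3cc(OC)cc(OC)c3)c(OC)c2)cc1 | intermediate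
20 | (3,5-dimethoxyphenyl){2-hydroxy-6-methoxy-4-[(E)-2-(4-methoxyphenyl)ethenyl]phenyl}methanone | COc1ccc(/C=C/c2cc(O)c(C(=O)c3cc(OC)cc(OC)c3)c(OC)c2)cc1 | intermediate
21 | (3,5-dimethoxyphenyl){2-{[(2S,3S)-2-(2,4-dimethoxyphenyl)-3-(3,5-dimethoxyphenyl)-4-methoxy-2,3-dihydro-1-benzofuran-7-yl]methoxy}-6-methoxy-4-[(E)-2-(4-methoxyphenyl)ethenyl]phenyl}methanone | COc1ccc(/C=C/c2cc(OC)c(C(=O)c3cc(OC)cc(OC)c3)c(OCc3ccc(OC)c4c3O[C@H](c3ccc(OC)cc3OC)[C@H]4c3cc(OC)cc(OC)c3)c2)cc1 | intermediate
22 | hydrazone of 21 (E/Z mixture) | COc1ccc(/C=C/c2cc(OC)c(C(=NN)c3cc(OC)cc(OC)c3)c(OCc3ccc(OC)c4c3O[C@H](c3ccc(OC)cc3OC)[C@H]4c3cc(OC)cc(OC)c3)c2)cc1 | intermediate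
23 | diaryldiazomethane from 22 | COc1ccc(/C=C/c2cc(OC)c(C(=[N+]=[N-])c3cc(OC)cc(OC)c3)c(OCc3ccc(OC)c4c3O[C@H](c3ccc(OC)cc3OC)[C@H]4c3cc(OC)cc(OC)c3)c2)cc1 | intermediate (not isolated)
24 | (2R,3S,2'S,3'S)-2-epi-nona-O-methylgnetumontanin B (outer ring cis) | COc1ccc(/C=C/c2cc(OC)c3c(c2)O[C@@H](c2ccc(OC)c4c2O[C@H](c2ccc(OC)cc2OC)[C@H]4c2cc(OC)cc(OC)c2)[C@H]3c2cc(OC)cc(OC)c2)cc1 | intermediate
25 | nona-O-methylgnetumontanin B (2S,3S,2'S,3'S) | COc1ccc(/C=C/c2cc(OC)c3c(c2)O[C@H](c2ccc(OC)c4c2O[C@H](c2ccc(OC)cc2OC)[C@H]4c2cc(OC)cc(OC)c2)[C@H]3c2cc(OC)cc(OC)c2)cc1 | intermediate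
26 | gnetumontanin B (2S,3S,2'S,3'S) | Oc1ccc(/C=C/c2cc(O)c3c(c2)O[C@H](c2ccc(O)c4c2O[C@H](c2ccc(O)cc2O)[C@H]4c2cc(O)cc(O)c2)[C@H]3c2cc(O)cc(O)c2)cc1 | target

## Step count and least certain steps

Total: 17 steps. Longest linear sequence: 14 steps (steps 1–9 and 13–17, from 1,3-dimethoxybenzene). The stilbene branch (steps 10–12) joins at step 13.

**Step 7 (key step).** The most likely failure is poor discrimination of the carbene faces. The carbene-bearing ring of 11 has substituents in both ortho positions and must twist out of the carbene plane, unlike the mono-ortho-substituted models on which the use of this catalyst rests. Azine formation from the crowded diazo compound is the second concern.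
Fallback (from hydrazone 10, back at aldehyde 13): the ring closure is kept, but enantiopurity is taken from a separation instead of from the catalyst. Hydrazone 10 is oxidised as before and 11 is decomposed with achiral dirhodium tetraacetate, Rh2(OAc)4. This should give the cis acetal as a racemate, that is 12 together with its mirror image (2S,3R)-2-(2,4-dimethoxyphenyl)-3-(3,5-dimethoxyphenyl)-7-(1,3-dioxolan-2-yl)-4-methoxy-2,3-dihydro-1-benzofuran F1. The conditions of step 8 turn the pair into the racemic trans aldehyde, 13 with (2R,3R)-2-(2,4-dimethoxyphenyl)-3-(3,5-dimethoxyphenyl)-4-methoxy-2,3-dihydro-1-benzofuran-7-carbaldehyde F2. Preparative chromatography on a chiral stationary phase then returns 13.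

**Step 15.** Three processes can divert material: capture of the carbene by the electron-rich stilbene double bond of a second molecule, partial reduction of that alkene by adventitious diimide in step 14, and a mismatched pairing of the catalyst with the resident C2'/C3' centres. The last costs only material, because the C3 epimers are diastereomers.
Fallback (from Weinreb amide 2 and alcohol 14, back at 25): the alkene is introduced after the ring closure. 1-Chloro-3,5-dimethoxybenzene is lithiated between its methoxy groups (n-BuLi) to (4-chloro-2,6-dimethoxyphenyl)lithium F3 and acylated with 2 to (4-chloro-2,6-dimethoxyphenyl)(3,5-dimethoxyphenyl)methanone F4. BCl3 gives (4-chloro-2-hydroxy-6-methoxyphenyl)(3,5-dimethoxyphenyl)methanone F5. Mitsunobu coupling with 14 gives (4-chloro-2-{[(2S,3S)-2-(2,4-dimethoxyphenyl)-3-(3,5-dimethoxyphenyl)-4-methoxy-2,3-dihydro-1-benzofuran-7-yl]methoxy}-6-methoxyphenyl)(3,5-dimethoxyphenyl)methanone F6. Hydrazine gives the hydrazone of that ketone F7, MnO2 the corresponding diaryldiazomethane F8, and the appropriate Rh2(PTAD)4 enantiomer the outer-ring-cis 6-chloro bis(dihydrobenzofuran) F9, which TFA epimerises to the all-trans 6-chloro bis(dihydrobenzofuran) F10. A Heck reaction of the aryl chloride with 4-methoxystyrene (Pd2(dba)3, P(t-Bu)3, Cy2NMe, dioxane, heat) then gives 25.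

**Step 17.** The danger is ionisation of the inner C2'–O1' bond under the boron halide before the methoxy groups on the C2' aryl ring are complexed. Once O4' has lost its methyl group, the opened ring can reclose through either oxygen flanking C3a', giving a ring isomer. Incomplete cleavage of nine ethers and air oxidation of the free nonaphenol on silica add to the loss.
Fallback (from 25, back at 26): the product is not isolated as the free phenol. The crude demethylation mixture is acetylated (Ac2O, pyridine, DMAP) to gnetumontanin B nonaacetate F11, which is purified by ordinary chromatography and freed from partially methylated and ring-isomeric material. Mild transesterification (K2CO3, degassed MeOH, 0 °C) then releases 26. If ring opening proves intrinsic, the structural remedy is to carry the oxygens of the C2' aryl ring as silyl ethers from building block 8 onwards and to unmask them with fluoride before the boron halide is applied.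

**Step 6 (and likewise step 14).** Condensation may stall because the ketone carbon is shielded by two ortho oxygen substituents and by two aryl rings twisted out of conjugation.
Fallback (from ketone 9, back at hydrazone 10): the carbonyl is first made a better electrophile. Lawesson's reagent (PhMe, 80 °C) converts 9 into {2-[(2,4-dimethoxyphenyl)methoxy]-3-(1,3-dioxolan-2-yl)-6-methoxyphenyl}(3,5-dimethoxyphenyl)methanethione F12, and hydrazine hydrate in EtOH at room temperature displaces sulfur to give 10.

**Step 3.** Formylation may be slow because the magnesium phenoxide is chelated by the neighbouring ketone and deactivated.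
Fallback (from Weinreb amide 2, back at aldehyde 6): the formyl carbon is bought with the ring. 2,4-Dimethoxybenzaldehyde is converted into 2-(2,4-dimethoxyphenyl)-1,3-dioxolane F13. Lithiation between the two methoxy groups (n-BuLi, THF) gives [3-(1,3-dioxolan-2-yl)-2,6-dimethoxyphenyl]lithium F14, and acylation with 2 gives [3-(1,3-dioxolan-2-yl)-2,6-dimethoxyphenyl](3,5-dimethoxyphenyl)methanone F15. BCl3 then removes the acetal and the methyl group of the methoxy that lies between the two carbonyl groups, giving 6.

## Further compounds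

F1 | step 7 | (2S,3R)-2-(2,4-dimethoxyphenyl)-3-(3,5-dimethoxyphenyl)-7-(1,3-dioxolan-2-yl)-4-methoxy-2,3-dihydro-1-benzofuran | O1CCOC1c1ccc(OC)c2c1O[C@H](c1ccc(OC)cc1OC)[C@@H]2c1cc(OC)cc(OC)c1
F2 | step 7 | (2R,3R)-2-(2,4-dimethoxyphenyl)-3-(3,5-dimethoxyphenyl)-4-methoxy-2,3-dihydro-1-benzofuran-7-carbaldehyde | O=Cc1ccc(OC)c2c1O[C@@H](c1ccc(OC)cc1OC)[C@@H]2c1cc(OC)cc(OC)c1
F3 | step 15 | (4-chloro-2,6-dimethoxyphenyl)lithium | [Li]c1c(OC)cc(Cl)cc1OC
F4 | step 15 | (4-chloro-2,6-dimethoxyphenyl)(3,5-dimethoxyphenyl)methanone | COc1cc(Cl)cc(OC)c1C(=O)c1cc(OC)cc(OC)c1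
F5 | step 15 | (4-chloro-2-hydroxy-6-methoxyphenyl)(3,5-dimethoxyphenyl)methanone | COc1cc(Cl)cc(O)c1C(=O)c1cc(OC)cc(OC)c1
F6 | step 15 | (4-chloro-2-{[(2S,3S)-2-(2,4-dimethoxyphenyl)-3-(3,5-dimethoxyphenyl)-4-methoxy-2,3-dihydro-1-benzofuran-7-yl]methoxy}-6-methoxyphenyl)(3,5-dimethoxyphenyl)methanone | COc1cc(Cl)cc(OCc2ccc(OC)c3c2O[C@H](c2ccc(OC)cc2OC)[C@H]3c2cc(OC)cc(OC)c2)c1C(=O)c1cc(OC)cc(OC)c1
F7 | step 15 | hydrazone of F6 | COc1cc(Cl)cc(OCc2ccc(OC)c3c2O[C@H](c2ccc(OC)cc2OC)[C@H]3c2cc(OC)cc(OC)c2)c1C(=NN)c1cc(OC)cc(OC)c1
F8 | step 15 | diaryldiazomethane from F7 | COc1cc(Cl)cc(OCc2ccc(OC)c3c2O[C@H](c2ccc(OC)cc2OC)[C@H]3c2cc(OC)cc(OC)c2)c1C(=[N+]=[N-])c1cc(OC)cc(OC)c1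
F9 | step 15 | (2R,3S)-6-chloro-2-[(2S,3S)-2-(2,4-dimethoxyphenyl)-3-(3,5-dimethoxyphenyl)-4-methoxy-2,3-dihydro-1-benzofuran-7-yl]-3-(3,5-dimethoxyphenyl)-4-methoxy-2,3-dihydro-1-benzofuran | Clc1cc(OC)c2c(c1)O[C@@H](c1ccc(OC)c3c1O[C@H](c1ccc(OC)cc1OC)[C@H]3c1cc(OC)cc(OC)c1)[C@H]2c1cc(OC)cc(OC)c1
F10 | step 15 | (2S,3S)-6-chloro-2-[(2S,3S)-2-(2,4-dimethoxyphenyl)-3-(3,5-dimethoxyphenyl)-4-methoxy-2,3-dihydro-1-benzofuran-7-yl]-3-(3,5-dimethoxyphenyl)-4-methoxy-2,3-dihydro-1-benzofuran | Clc1cc(OC)c2c(c1)O[C@H](c1ccc(OC)c3c1O[C@H](c1ccc(OC)cc1OC)[C@H]3c1cc(OC)cc(OC)c1)[C@H]2c1cc(OC)cc(OC)c1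
F11 | step 17 | gnetumontanin B nonaacetate | CC(=O)Oc1ccc(/C=C/c2cc(OC(C)=O)c3c(c2)O[C@H](c2ccc(OC(C)=O)c4c2O[C@H](c2ccc(OC(C)=O)cc2OC(C)=O)[C@H]4c2cc(OC(C)=O)cc(OC(C)=O)c2)[C@H]3c2cc(OC(C)=O)cc(OC(C)=O)c2)cc1
F12 | step 6 | {2-[(2,4-dimethoxyphenyl)methoxy]-3-(1,3-dioxolan-2-yl)-6-methoxyphenyl}(3,5-dimethoxyphenyl)methanethione | COc1ccc(C2OCCO2)c(OCc2ccc(OC)cc2OC)c1C(=S)c1cc(OC)cc(OC)c1
F13 | step 3 | 2-(2,4-dimethoxyphenyl)-1,3-dioxolane | COc1ccc(C2OCCO2)c(OC)c1
F14 | step 3 | [3-(1,3-dioxolan-2-yl)-2,6-dimethoxyphenyl]lithium | COc1ccc(C2OCCO2)c(OC)c1[Li]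
F15 | step 3 | [3-(1,3-dioxolan-2-yl)-2,6-dimethoxyphenyl](3,5-dimethoxyphenyl)methanone | COc1ccc(C2OCCO2)c(OC)c1C(=O)c1cc(OC)cc(OC)c1
A1 | alternative 1 | methyl (E)-5-diazo-4-oxopent-2-enoate | COC(=O)/C=C/C(=O)C=[N+]=[N-]
A2 | alternative 1 | {[4-(2,4-dimethoxyphenyl)-3-(3,5-dimethoxyphenyl)-4-methoxybut-1-yn-1-yl]oxy}tri(propan-2-yl)silane | CC(C)[Si](OC#C[C@H](c1cc(OC)cc(OC)c1)[C@H](OC)c1ccc(OC)cc1OC)(C(C)C)C(C)C
A3 | alternative 1 | methyl 3-[2-(2,4-dimethoxyphenyl)-1-(3,5-dimethoxyphenyl)-2-methoxyethyl]-2-hydroxy-4-[(triisopropylsilyl)oxy]benzoate | COC(=O)c1ccc(O[Si](C(C)C)(C(C)C)C(C)C)c([C@H](c2cc(OC)cc(OC)c2)[C@H](OC)c2ccc(OC)cc2OC)c1O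
A4 | alternative 2 | (2S,3S)-7-bromo-2-(2,4-dimethoxyphenyl)-3-(3,5-dimethoxyphenyl)-4-methoxy-2,3-dihydro-1-benzofuran | Brc1ccc(OC)c2c1O[C@H](c1ccc(OC)cc1OC)[C@H]2c1cc(OC)cc(OC)c1
A5 | alternative 2 | 2-[(E)-2-(3,5-dimethoxyphenyl)ethenyl]-4,4,5,5-tetramethyl-1,3,2-dioxaborolane | COc1cc(/C=C/B2OC(C)(C)C(C)(C)O2)cc(OC)c1
A6 | alternative 2 | 2,6-bis(methoxymethoxy)-4-[(E)-2-(4-methoxyphenyl)ethenyl]phenyl trifluoromethanesulfonate | COCOc1cc(/C=C/c2ccc(OC)cc2)cc(OCOC)c1OS(=O)(=O)C(F)(F)F
A7 | alternative 2 | pinacol boronate of the 1,2,2-triarylethane (boron on C2) | CC1(C)OB(OC1(C)C)[C@H](c1ccc(OC)c2c1O[C@H](c1ccc(OC)cc1OC)[C@H]2c1cc(OC)cc(OC)c1)[C@H](c1c(OCOC)cc(/C=C/c2ccc(OC)cc2)cc1OCOC)c1cc(OC)cc(OC)c1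
A8 | alternative 3 | 3-alkoxy-5-[(E)-2-(4-methoxyphenyl)ethenyl]pyridazine carrying the C2/C3 unit and the alkynyl pinacol boronate | COc1ccc(/C=C/c2cnnc(O[C@H](c3ccc(OC)c4c3O[C@H](c3ccc(OC)cc3OC)[C@H]4c3cc(OC)cc(OC)c3)[C@H](C#CB3OC(C)(C)C(C)(C)O3)c3cc(OC)cc(OC)c3)c2)cc1
A9 | alternative 3 | octa-O-methyl gnetumontanin B skeleton with a pinacol boronate at C4 | COc1ccc(/C=C/c2cc(B5OC(C)(C)C(C)(C)O5)c3c(c2)O[C@H](c2ccc(OC)c4c2O[C@H](c2ccc(OC)cc2OC)[C@H]4c2cc(OC)cc(OC)c2)[C@H]3c2cc(OC)cc(OC)c2)cc1
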